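**Retrosynthetic overview**

- Salvianolic acid D ⇒ hydrolytic opening of a benzofuran-2(3H)-one, which masks the 3-OH and the CH2CO2H together, plus removal of four benzyl groups.
- Cinnamate C=C and ester C–O ⇒ three-component union of tribenzyl (R)-danshensu, Ph3P=C=C=O and a lactone aldehyde (Wittig). The (R)-centre comes from the chiral pool and is never touched.
- Key C–C bond (ring C2–CH2CO2H) ⇒ 4-(benzyloxy)-3-hydroxybenzaldehyde + ethyl (methylthio)acetate: O-sulfonium ylide, then [2,3]-shift to the only free ortho carbon. The thioacetate acts as an α-carbonyl cation equivalent towards the nucleophilic arene carbon; sulfur is cut out later with zinc.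
- Rings: both benzene rings are bought. The only ring made is the γ-lactone (step 1), and it is opened again in the last step.

Assumption: sodium (R)-danshensu (sodium salvianate A, sold in bulk as the extracted salt) is taken as a cheap commercial chiral-pool starting material.

**Step 1**
Reactants: 1 4-(benzyloxy)-3-hydroxybenzaldehyde; 2 ethyl (methylsulfanyl)acetate
Product: 7 rac-7-(benzyloxy)-3-(methylsulfanyl)-2-oxo-2,3-dihydro-1-benzofuran-4-carbaldehyde, via chlorosulfonium chloride 3 (not isolated), via aryloxysulfonium chloride 4 (not isolated), via sulfonium ylide 5 (not isolated), via hydroxy ester 6 (not isolated)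
Conditions: 2, SO2Cl2 (1.0 equiv), CH2Cl2, −78 °C; then 1, −78 → −40 °C; Et3N (2.2 equiv), −78 °C → rt; then TsOH·H2O (cat.), PhMe, 110 °C (−EtOH)
Reagents that add atoms: none
Why: Gassman-type ortho-alkylation of a phenol, in which the chlorosulfonium salt 3 is captured at the phenol oxygen, Et3N forms the ester-stabilised ylide 5, and its [2,3]-sigmatropic (Sommelet–Hauser-type) rearrangement can deliver the acetate α-carbon only to C2 because the other ortho position carries OBn; acid then closes the γ-lactone, and the new C3 centre is racemic and is erased in step 4.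

**Step 2**
Reactants: 8 sodium (2R)-3-(3,4-dihydroxyphenyl)-2-hydroxypropanoate (sodium danshensu)
Product: 9 benzyl (2R)-3-[3,4-bis(benzyloxy)phenyl]-2-hydroxypropanoate
Conditions: BnBr (3.2 equiv), K2CO3, DMF, rt, N2
Reagents that add atoms: benzyl bromide, BrCc1ccccc1
Why: Williamson/carboxylate O-alkylation, in which the carboxylate and the two phenoxides are benzylated while the much less acidic secondary alcohol stays free and the (R)-centre, which K2CO3 does not enolise at rt, is carried over unchanged from the chiral pool.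

**Step 3**
Reactants: 9 benzyl (2R)-3-[3,4-bis(benzyloxy)phenyl]-2-hydroxypropanoate; 10 (triphenylphosphoranylidene)ketene (Bestmann ylide); 7 rac-7-(benzyloxy)-3-(methylsulfanyl)-2-oxo-2,3-dihydro-1-benzofuran-4-carbaldehyde
Product: 12 benzyl (2R)-3-[3,4-bis(benzyloxy)phenyl]-2-({(2E)-3-[7-(benzyloxy)-3-(methylsulfanyl)-2-oxo-2,3-dihydro-1-benzofuran-4-yl]prop-2-enoyl}oxy)propanoate (1:1 epimers at lactone C3), via ester ylide 11 (not isolated)
Conditions: 9 (1.05 equiv), 10 (1.0 equiv), THF, 60 °C until 10 is consumed; then 7 (0.9 equiv), 60 °C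
Reagents that add atoms: none
Why: Three-component Bestmann-ylide coupling, in which O–H addition of 9 across the ketene C=C of 10 gives the stabilised ester ylide 11, whose neutral Wittig reaction with the aromatic aldehyde is E-selective and leaves the (R)-centre untouched; the C3–SMe group keeps the CH-acidic lactone from Knoevenagel self-condensation.

**Step 4**
Reactants: 12 benzyl (2R)-3-[3,4-bis(benzyloxy)phenyl]-2-({(2E)-3-[7-(benzyloxy)-3-(methylsulfanyl)-2-oxo-2,3-dihydro-1-benzofuran-4-yl]prop-2-enoyl}oxy)propanoate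
Product: 13 benzyl (2R)-3-[3,4-bis(benzyloxy)phenyl]-2-({(2E)-3-[7-(benzyloxy)-2-oxo-2,3-dihydro-1-benzofuran-4-yl]prop-2-enoyl}oxy)propanoate
Conditions: Zn dust (activated), AcOH/THF, 40 °C
Reagents that add atoms: none
Why: Dissolving-metal reductive cleavage of an α-heteroatom-substituted carbonyl compound (Zn/AcOH desulfurisation of an α-(methylthio)arylacetate), in which electron transfer expels methanethiolate to give the aromatic 2-oxidobenzofuran enolate that is protonated, so both C3 epimers converge to one compound while the cinnamate, the benzyl groups and the α-acyloxy ester are not reduced.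

**Step 5**
Reactants: 13 benzyl (2R)-3-[3,4-bis(benzyloxy)phenyl]-2-({(2E)-3-[7-(benzyloxy)-2-oxo-2,3-dihydro-1-benzofuran-4-yl]prop-2-enoyl}oxy)propanoate
Product: 15 salvianolic acid D, via lactone acid 14 (not isolated)
Conditions: BCl3 (10 equiv), pentamethylbenzene (12 equiv), CH2Cl2, −78 → 0 °C; then aq NaHCO3/THF (pH 8–9), rt, Ar; then 1 M HCl to pH 2
Reagents that add atoms: water, O
Why: Lewis-acid debenzylation with a cation scavenger (BCl3/pentamethylbenzene) removes the three aryl benzyl ethers and the benzyl ester without touching the C=C or the alkyl cinnamate linkage, and the phenolic γ-lactone of 14 is then hydrolysed at pH 8–9 much faster than the alkyl ester; no stereocentre is affected.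

**Compound list**

1 | 4-(benzyloxy)-3-hydroxybenzaldehyde | O=Cc1ccc(OCc2ccccc2)c(O)c1 | starting material
2 | ethyl (methylsulfanyl)acetate | CCOC(=O)CSC | starting material
3 | chloro(2-ethoxy-2-oxoethyl)methylsulfonium chloride | CCOC(=O)C[S+](C)Cl.[Cl-] | intermediate
4 | [2-(benzyloxy)-5-formylphenoxy](2-ethoxy-2-oxoethyl)methylsulfonium chloride | CCOC(=O)C[S+](C)Oc1cc(C=O)ccc1OCc1ccccc1.[Cl-] | intermediate
5 | [2-(benzyloxy)-5-formylphenoxy](methyl)sulfonium (ethoxycarbonyl)methylide | CCOC(=O)[CH-][S+](C)Oc1cc(C=O)ccc1OCc1ccccc1 | intermediate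
6 | ethyl rac-2-[3-(benzyloxy)-6-formyl-2-hydroxyphenyl]-2-(methylsulfanyl)acetate | CCOC(=O)C(SC)c1c(O)c(OCc2ccccc2)ccc1C=O | intermediate
7 | rac-7-(benzyloxy)-3-(methylsulfanyl)-2-oxo-2,3-dihydro-1-benzofuran-4-carbaldehyde | O=Cc1ccc(OCc2ccccc2)c2OC(=O)C(SC)c12 | intermediate
8 | sodium (2R)-3-(3,4-dihydroxyphenyl)-2-hydroxypropanoate (sodium danshensu) | [Na+].[O-]C(=O)[C@H](O)Cc1ccc(O)c(O)c1 | starting material
9 | benzyl (2R)-3-[3,4-bis(benzyloxy)phenyl]-2-hydroxypropanoate | O=C(OCc1ccccc1)[C@H](O)Cc1ccc(OCc2ccccc2)c(OCc2ccccc2)c1 | intermediate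
10 | (triphenylphosphoranylidene)ketene | O=C=C=P(c1ccccc1)(c1ccccc1)c1ccccc1 | starting material
11 | (2R)-1-(benzyloxy)-3-[3,4-bis(benzyloxy)phenyl]-1-oxopropan-2-yl (triphenylphosphoranylidene)acetate | O=C(OCc1ccccc1)[C@H](OC(=O)C=P(c2ccccc2)(c2ccccc2)c2ccccc2)Cc1ccc(OCc2ccccc2)c(OCc2ccccc2)c1 | intermediate
12 | benzyl (2R)-3-[3,4-bis(benzyloxy)phenyl]-2-({(2E)-3-[7-(benzyloxy)-3-(methylsulfanyl)-2-oxo-2,3-dihydro-1-benzofuran-4-yl]prop-2-enoyl}oxy)propanoate (C3 of the lactone unassigned, 1:1) | O=C(OCc1ccccc1)[C@H](OC(=O)/C=C/c1ccc(OCc2ccccc2)c2OC(=O)C(SC)c12)Cc1ccc(OCc2ccccc2)c(OCc2ccccc2)c1 | intermediate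
13 | benzyl (2R)-3-[3,4-bis(benzyloxy)phenyl]-2-({(2E)-3-[7-(benzyloxy)-2-oxo-2,3-dihydro-1-benzofuran-4-yl]prop-2-enoyl}oxy)propanoate | O=C(OCc1ccccc1)[C@H](OC(=O)/C=C/c1ccc(OCc2ccccc2)c2OC(=O)Cc12)Cc1ccc(OCc2ccccc2)c(OCc2ccccc2)c1 | intermediate
14 | (2R)-3-(3,4-dihydroxyphenyl)-2-({(2E)-3-(7-hydroxy-2-oxo-2,3-dihydro-1-benzofuran-4-yl)prop-2-enoyl}oxy)propanoic acid | O=C(O)[C@H](OC(=O)/C=C/c1ccc(O)c2OC(=O)Cc12)Cc1ccc(O)c(O)c1 | intermediate
15 | salvianolic acid D, (2R)-2-({(2E)-3-[2-(carboxymethyl)-3,4-dihydroxyphenyl]prop-2-enoyl}oxy)-3-(3,4-dihydroxyphenyl)propanoic acid | O=C(O)Cc1c(/C=C/C(=O)O[C@H](Cc2ccc(O)c(O)c2)C(=O)O)ccc(O)c1O | target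

**Totals**

Total step count: 5. Longest linear sequence: 4 steps (1 → 3 → 4 → 5, or 2 → 3 → 4 → 5).

**Three steps most likely to fail**

Step 1. The risks are Pummerer chlorination of the chlorosulfonium salt before the phenol captures it, and a sluggish [2,3]-shift into the hindered C2 position. The fallback sets out from 1 and comes back to the route at 13. It brings in the acetic acid carbon by an aromatic Claisen rearrangement instead: 1 is O-allylated (allyl bromide, K2CO3, acetone) to 3-(allyloxy)-4-(benzyloxy)benzaldehyde F1, which rearranges at 190 °C in N,N-diethylaniline into the only free ortho position to give 2-allyl-4-(benzyloxy)-3-hydroxybenzaldehyde F2. Lemieux–Johnson cleavage (OsO4 cat., NaIO4, 2,6-lutidine, dioxane/H2O) gives the arylacetaldehyde as its cyclic lactol, 7-(benzyloxy)-2-hydroxy-2,3-dihydro-1-benzofuran-4-carbaldehyde F3. Fétizon oxidation (Ag2CO3 on Celite, PhMe, reflux) gives 7-(benzyloxy)-2-oxo-2,3-dihydro-1-benzofuran-4-carbaldehyde F4. Olefination of F4 with ylide 11 (made from 9 and 10 as in step 3, run at 40 °C to limit Knoevenagel self-condensation of the CH-acidic lactone) gives 13 directly, so step 4 is not needed.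

Step 3. The risks are slow addition of the hindered α-hydroxy ester to 10, and intramolecular Wittig attack of 11 on its own benzyl ester (tetronate formation) before the aldehyde is added. The fallback sets out from 9 and comes back to the route at 11. The ylide is built stepwise and cold: 9 is acylated with bromoacetyl bromide (pyridine, CH2Cl2, 0 °C) to benzyl (2R)-3-[3,4-bis(benzyloxy)phenyl]-2-[(bromoacetyl)oxy]propanoate F5. PPh3 (EtOAc, rt) converts it into {2-[(2R)-1-(benzyloxy)-3-[3,4-bis(benzyloxy)phenyl]-1-oxopropan-2-yl]oxy-2-oxoethyl}triphenylphosphonium bromide F6. Cold aqueous Na2CO3/CH2Cl2 liberates ylide 11, now isolated, which is condensed with 7 in CH2Cl2 at rt to reach 12.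

Step 4. The risks are a C–SMe bond that zinc cleaves too slowly, and competing reduction of the cinnamate if forcing conditions are needed. The fallback sets out from 12 and comes back to the route at 13. Sulfur is first activated by oxidation: mCPBA (1.0 equiv, CH2Cl2, −78 °C) gives benzyl (2R)-3-[3,4-bis(benzyloxy)phenyl]-2-({(2E)-3-[7-(benzyloxy)-3-(methanesulfinyl)-2-oxo-2,3-dihydro-1-benzofuran-4-yl]prop-2-enoyl}oxy)propanoate F7. Its much more easily reduced C–S(O) bond is then cut with aluminium amalgam (THF/H2O, 0 °C) to give 13.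

**Further compounds**

F1 | step 1 | 3-(allyloxy)-4-(benzyloxy)benzaldehyde | C=CCOc1cc(C=O)ccc1OCc1ccccc1
F2 | step 1 | 2-allyl-4-(benzyloxy)-3-hydroxybenzaldehyde | C=CCc1c(O)c(OCc2ccccc2)ccc1C=O
F3 | step 1 | rac-7-(benzyloxy)-2-hydroxy-2,3-dihydro-1-benzofuran-4-carbaldehyde | O=Cc1ccc(OCc2ccccc2)c2OC(O)Cc12
F4 | step 1 | 7-(benzyloxy)-2-oxo-2,3-dihydro-1-benzofuran-4-carbaldehyde | O=Cc1ccc(OCc2ccccc2)c2OC(=O)Cc12
F5 | step 3 | benzyl (2R)-3-[3,4-bis(benzyloxy)phenyl]-2-[(bromoacetyl)oxy]propanoate | O=C(OCc1ccccc1)[C@H](OC(=O)CBr)Cc1ccc(OCc2ccccc2)c(OCc2ccccc2)c1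
F6 | step 3 | {2-[(2R)-1-(benzyloxy)-3-[3,4-bis(benzyloxy)phenyl]-1-oxopropan-2-yl]oxy-2-oxoethyl}triphenylphosphonium bromide | O=C(OCc1ccccc1)[C@H](OC(=O)C[P+](c2ccccc2)(c2ccccc2)c2ccccc2)Cc1ccc(OCc2ccccc2)c(OCc2ccccc2)c1.[Br-]
F7 | step 4 | benzyl (2R)-3-[3,4-bis(benzyloxy)phenyl]-2-({(2E)-3-[7-(benzyloxy)-3-(methanesulfinyl)-2-oxo-2,3-dihydro-1-benzofuran-4-yl]prop-2-enoyl}oxy)propanoate | O=C(OCc1ccccc1)[C@H](OC(=O)/C=C/c1ccc(OCc2ccccc2)c2OC(=O)C(S(C)=O)c12)Cc1ccc(OCc2ccccc2)c(OCc2ccccc2)c1
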